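**Plan**

- Retrosynthesis: after O-debenzylation, the C1–C4 bond (carbonyl carbon to benzylic CH2) is re-formed on paper, turning the tetralone into a benzo-fused bicyclo[2.2.0]hexan-1-ol. The two aryl bonds C8a–C1 and C4a–C4 are then cut as a [2+2] retron to the C4a≡C8a aryne and a 3-benzyloxy-1-silyloxycyclobutene.
- Enabling feature: C1 and C4 sit on the adjacent ring carbons C8a and C4a and are bridged by C2–C3, so they are a masked four-membered enol ether. The C8 oxygen polarises the aryne so that C4 goes to C4a and C1 to C8a.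
- Further cuts: the pyranone ring (C4–C5 and O1–C2, from a methyl ketone and malonyl dichloride), the aryl–acetyl bond (Hoesch), and the C–I, O–benzyl and O–triflyl bonds of a 5-phenylresorcinol core.
- Forward order: the resorcinol ring is dressed (acetyl, iodide, benzyl ether, triflate), the pyranone ring is built, the benzocyclobutene ring is closed onto the cyclobutene (key step), the central bond is broken by alkoxy-radical β-scission to give the six-membered ketone ring, and the benzyl groups are removed.
- Stereochemistry: the only stereocentre (C3, S) comes from enantioselective deprotonation of prochiral 3-(benzyloxy)cyclobutanone by a chiral lithium amide. The position of the enol double bond fixes which methylene becomes C4; the stereocentres made in the key step are erased.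

Key step: step 8

Assumption: biphenyl-3,5-diol and 3-(benzyloxy)cyclobutan-1-one are taken as catalogue compounds; arene intermediates are numbered as biphenyls, the target and late intermediates as 1-tetralones (C1 carbonyl, C3 carbinol, C4a and C8a ring-fusion carbons).

**Route**

Step 1
Reactants: 1 biphenyl-3,5-diol (5-phenylresorcinol)
Product: 3 1-(3,5-dihydroxy-[1,1'-biphenyl]-2-yl)ethan-1-one, via ketiminium chloride 2 (not isolated)
Conditions: MeCN, ZnCl2, HCl (g), Et2O, 0 °C; then H2O, 100 °C
Reagents that add atoms: acetonitrile CC#N; water O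
Why: Houben–Hoesch acylation of a resorcinol, expected (as with other 5-substituted resorcinols) para to one hydroxyl and ortho to the other, at C2 next to the phenyl group, and limited to mono-acylation because the ketiminium salt deactivates the ring.

Step 2
Reactants: 3 1-(3,5-dihydroxy-[1,1'-biphenyl]-2-yl)ethan-1-one
Product: 4 1-(3,5-dihydroxy-4-iodo-[1,1'-biphenyl]-2-yl)ethan-1-one
Conditions: I2, HIO3, EtOH–H2O, 35 °C
Reagents that add atoms: iodine I-I; iodic acid OI(=O)=O
Why: Electrophilic iodination, which for 2,4-dihydroxyaryl ketones under iodine/iodic acid should go to the doubly activated position between the two hydroxyls (C4), the other free position being shielded by the phenyl group.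

Step 3
Reactants: 4 1-(3,5-dihydroxy-4-iodo-[1,1'-biphenyl]-2-yl)ethan-1-one
Product: 5 1-[5-(benzyloxy)-3-hydroxy-4-iodo-[1,1'-biphenyl]-2-yl]ethan-1-one
Conditions: BnBr (1.05 equiv), K2CO3, acetone, 50 °C
Reagents that add atoms: benzyl bromide BrCc1ccccc1
Why: Williamson etherification that should be selective for the C5 hydroxyl para to the acetyl group, because the C3 hydroxyl is held in a hydrogen bond to the ketone and is much less nucleophilic.

Step 4
Reactants: 5 1-[5-(benzyloxy)-3-hydroxy-4-iodo-[1,1'-biphenyl]-2-yl]ethan-1-one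
Product: 6 2-acetyl-5-(benzyloxy)-4-iodo-[1,1'-biphenyl]-3-yl trifluoromethanesulfonate
Conditions: Tf2O, pyridine, CH2Cl2, 0 °C to rt
Reagents that add atoms: trifluoromethanesulfonic anhydride O=S(=O)(OS(=O)(=O)C(F)(F)F)C(F)(F)F
Why: O-Sulfonylation of the remaining phenol gives the ortho-iodoaryl triflate that later serves as aryne precursor and also blocks the phenol, so that the pyranone annulation cannot divert to a chromone.

Step 5
Reactants: 6 2-acetyl-5-(benzyloxy)-4-iodo-[1,1'-biphenyl]-3-yl trifluoromethanesulfonate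
Product: 8 5-(benzyloxy)-2-(4-hydroxy-2-oxo-2H-pyran-6-yl)-4-iodo-[1,1'-biphenyl]-3-yl trifluoromethanesulfonate, via silyl enol ether 7 (not isolated)
Conditions: TMSOTf, Et3N, CH2Cl2, 0 °C; pentane, filtration; then malonyl dichloride, Et2O, −78 °C to rt
Reagents that add atoms: malonyl dichloride O=C(Cl)CC(=O)Cl
Why: Soft enolisation of the methyl ketone to its trimethylsilyl enol ether, C-acylation of this by malonyl dichloride and enol-lactonisation of the resulting 3,5-dioxoacyl chloride is a known one-flask route from methyl ketones to 6-substituted 4-hydroxy-2-pyranones and acts at the CH3 group, remote from the crowded ring.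

Step 6
Reactants: 8 5-(benzyloxy)-2-(4-hydroxy-2-oxo-2H-pyran-6-yl)-4-iodo-[1,1'-biphenyl]-3-yl trifluoromethanesulfonate
Product: 9 5-(benzyloxy)-2-[4-(benzyloxy)-2-oxo-2H-pyran-6-yl]-4-iodo-[1,1'-biphenyl]-3-yl trifluoromethanesulfonate
Conditions: BnOH, PPh3, DIAD, THF, 0 °C to rt
Reagents that add atoms: benzyl alcohol OCc1ccccc1
Why: Mitsunobu alkylation of the acidic 4-hydroxy-2-pyranone, which is known to go on the 4-oxygen, masks the only acidic and nucleophilic site before the aryne step with a group that leaves by hydrogenolysis.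

Step 7
Reactants: 10 3-(benzyloxy)cyclobutan-1-one
Product: 12 (R)-{[3-(benzyloxy)cyclobut-1-en-1-yl]oxy}trimethylsilane, via lithium enolate 11 (not isolated)
Conditions: C2-symmetric bis(1-phenylethyl)amine of the handedness that delivers the (R) enol ether, n-BuLi, THF, −78 °C; TMSCl; then 10 added slowly, −100 °C; Et3N, pentane work-up
Reagents that add atoms: chlorotrimethylsilane C[Si](C)(C)Cl
Why: Enantioselective deprotonation of a prochiral 3-substituted cyclobutanone by a C2-symmetric chiral lithium amide with internal silyl quench, in which the base distinguishes the two enantiotopic α-methylene groups and immediate silylation forestalls loss of benzyloxide from the enolate; the (R) configuration of the enol ether is the target's stereocentre, both antipodes of the amide being equally available.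

Step 8
Reactants: 9 5-(benzyloxy)-2-[4-(benzyloxy)-2-oxo-2H-pyran-6-yl]-4-iodo-[1,1'-biphenyl]-3-yl trifluoromethanesulfonate; 12 (R)-{[3-(benzyloxy)cyclobut-1-en-1-yl]oxy}trimethylsilane
Product: 16 (1S,8S,9R)-3,9-bis(benzyloxy)-6-[4-(benzyloxy)-2-oxo-2H-pyran-6-yl]-5-phenyltricyclo[6.2.0.0^{2,7}]deca-2,4,6-trien-1-ol, via arylmagnesium chloride 13 (not isolated), via aryne 14 (not isolated), via silyl ether 15 (not isolated)
Conditions: 12 (3 equiv), Me3SiCH2MgCl (1.3 equiv, slow addition), THF, −78 to −30 °C; then citric acid, MeOH, 0 °C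
Reagents that add atoms: none
Why: Iodine–magnesium exchange at C4 of 9 with the weakly nucleophilic silylmethyl Grignard reagent and loss of the neighbouring triflate should release aryne 14 at −78 °C, the =CH carbon of enol ether 12 then adds to the aryne carbon that carried the triflate and the aryl anion so formed collapses onto the silyloxocarbenium carbon, so that the aryl–CH and aryl–C(O) bonds arise in a single stepwise polar [2+2] cycloaddition. The closest known reaction type is the [2+2] cycloaddition of 3-alkoxyarynes with ketene silyl acetals and enol ethers, which gives benzocyclobutenone acetals and benzocyclobutenyl ethers with the oxygenated carbon next to the alkoxy group. The one ring closed is the four-membered benzocyclobutene ring, by 4-exo-trig attack of the aryl anion on the oxocarbenium carbon, and it shares the old C1–C2 bond of the cyclobutene, so that a benzo-fused bicyclo[2.2.0]hexane results. Two stereocentres are created (C1 and C8 of 16): they are cis by necessity of the ring fusion and should form on the face of the enol ether opposite to the C3 benzyloxy group, and both are erased in step 9, while the carbinol stereocentre set in step 7 is not touched. The step needs regioselectivity and chemoselectivity: the first is secured by the C5 benzyloxy group of the aryne, whose inductive pull directs the nucleophilic carbon to the distal aryne carbon and the developing negative charge to the carbon beside oxygen (the small CH terminus also suits the more hindered carbon next to the pyranone), the second by the excess of the strained electron-rich enol ether and the low temperature, which should keep the aryne away from the pyranone diene and the Grignard reagent. Mild acidic methanolysis during work-up removes the trimethylsilyl group so that cyclobutenol 16 is isolated.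

Step 9
Reactants: 16 (1S,8S,9R)-3,9-bis(benzyloxy)-6-[4-(benzyloxy)-2-oxo-2H-pyran-6-yl]-5-phenyltricyclo[6.2.0.0^{2,7}]deca-2,4,6-trien-1-ol
Product: 17 (S)-3,8-bis(benzyloxy)-5-[4-(benzyloxy)-2-oxo-2H-pyran-6-yl]-6-phenyl-3,4-dihydronaphthalen-1(2H)-one
Conditions: [Ir(dF(CF3)ppy)2(5,5'-d(CF3)bpy)]PF6 (2 mol %), 2,4,6-collidine, PhSH (25 mol %), CH2Cl2, blue LEDs, rt
Reagents that add atoms: none
Why: Photocatalytic proton-coupled electron transfer ring-opening of a tertiary cycloalkanol, in which the alkoxy radical at C1 should undergo β-scission of the central C1–C8 bond (the only cleavage that opens both four-membered rings and gives a secondary benzylic radical) and hydrogen-atom transfer from the thiol then leaves the benzylic CH2, a radical pathway chosen because a carbanion at this position would expel the adjacent benzyloxy group; the C3 stereocentre is untouched.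

Step 10
Reactants: 17 (S)-3,8-bis(benzyloxy)-5-[4-(benzyloxy)-2-oxo-2H-pyran-6-yl]-6-phenyl-3,4-dihydronaphthalen-1(2H)-one
Product: 18 Wailupemycin F, (S)-3,8-dihydroxy-5-(4-hydroxy-2-oxo-2H-pyran-6-yl)-6-phenyl-3,4-dihydronaphthalen-1(2H)-one
Conditions: H2 (1 atm), 10% Pd/C, EtOAc–MeOH, rt
Reagents that add atoms: none
Why: Hydrogenolysis of the three benzyl ethers (aryl, vinylogous ester and secondary alkyl) under neutral conditions, chosen because the β-hydroxy ketone would aromatise to a naphthol under acid or base; no stereocentre is affected.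

**Compound list**

1 | biphenyl-3,5-diol | Oc1cc(O)cc(-c2ccccc2)c1 | starting material
2 | 1-(3,5-dihydroxy-[1,1'-biphenyl]-2-yl)ethan-1-iminium chloride (not isolated) | CC(=[NH2+])c1c(O)cc(O)cc1-c1ccccc1.[Cl-] | intermediate
3 | 1-(3,5-dihydroxy-[1,1'-biphenyl]-2-yl)ethan-1-one | CC(=O)c1c(O)cc(O)cc1-c1ccccc1 | intermediate
4 | 1-(3,5-dihydroxy-4-iodo-[1,1'-biphenyl]-2-yl)ethan-1-one | CC(=O)c1c(O)c(I)c(O)cc1-c1ccccc1 | intermediate
5 | 1-[5-(benzyloxy)-3-hydroxy-4-iodo-[1,1'-biphenyl]-2-yl]ethan-1-one | CC(=O)c1c(O)c(I)c(OCc2ccccc2)cc1-c1ccccc1 | intermediate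
6 | 2-acetyl-5-(benzyloxy)-4-iodo-[1,1'-biphenyl]-3-yl trifluoromethanesulfonate | CC(=O)c1c(OS(=O)(=O)C(F)(F)F)c(I)c(OCc2ccccc2)cc1-c1ccccc1 | intermediate
7 | 5-(benzyloxy)-4-iodo-2-{1-[(trimethylsilyl)oxy]ethenyl}-[1,1'-biphenyl]-3-yl trifluoromethanesulfonate (not isolated) | C=C(O[Si](C)(C)C)c1c(OS(=O)(=O)C(F)(F)F)c(I)c(OCc2ccccc2)cc1-c1ccccc1 | intermediate
8 | 5-(benzyloxy)-2-(4-hydroxy-2-oxo-2H-pyran-6-yl)-4-iodo-[1,1'-biphenyl]-3-yl trifluoromethanesulfonate | O=c1cc(O)cc(-c2c(OS(=O)(=O)C(F)(F)F)c(I)c(OCc3ccccc3)cc2-c2ccccc2)o1 | intermediate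
9 | 5-(benzyloxy)-2-[4-(benzyloxy)-2-oxo-2H-pyran-6-yl]-4-iodo-[1,1'-biphenyl]-3-yl trifluoromethanesulfonate | O=c1cc(OCc2ccccc2)cc(-c2c(OS(=O)(=O)C(F)(F)F)c(I)c(OCc3ccccc3)cc2-c2ccccc2)o1 | intermediate
10 | 3-(benzyloxy)cyclobutan-1-one | O=C1CC(OCc2ccccc2)C1 | starting material
11 | lithium (R)-3-(benzyloxy)cyclobut-1-en-1-olate (not isolated) | [Li]OC1=C[C@H](OCc2ccccc2)C1 | intermediate
12 | (R)-{[3-(benzyloxy)cyclobut-1-en-1-yl]oxy}trimethylsilane | C[Si](C)(C)OC1=C[C@H](OCc2ccccc2)C1 | intermediate
13 | {5-(benzyloxy)-2-[4-(benzyloxy)-2-oxo-2H-pyran-6-yl]-3-[(trifluoromethanesulfonyl)oxy]-[1,1'-biphenyl]-4-yl}magnesium chloride (not isolated) | O=c1cc(OCc2ccccc2)cc(-c2c(OS(=O)(=O)C(F)(F)F)c([Mg]Cl)c(OCc3ccccc3)cc2-c2ccccc2)o1 | intermediate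
14 | 5-(benzyloxy)-2-[4-(benzyloxy)-2-oxo-2H-pyran-6-yl]-3,4-didehydro-1,1'-biphenyl, the 3,4-aryne (not isolated) | O=c1cc(OCc2ccccc2)cc(C2=C(c3ccccc3)C=C(OCc3ccccc3)C#C2)o1 | intermediate
15 | {[(1S,8S,9R)-3,9-bis(benzyloxy)-6-[4-(benzyloxy)-2-oxo-2H-pyran-6-yl]-5-phenyltricyclo[6.2.0.0^{2,7}]deca-2,4,6-trien-1-yl]oxy}trimethylsilane; cis ring fusion, 9-benzyloxy group anti to the arene (not isolated) | C[Si](C)(C)O[C@@]12C[C@@H](OCc3ccccc3)[C@@H]1c1c(-c3cc(OCc4ccccc4)cc(=O)o3)c(-c3ccccc3)cc(OCc3ccccc3)c12 | intermediate
16 | (1S,8S,9R)-3,9-bis(benzyloxy)-6-[4-(benzyloxy)-2-oxo-2H-pyran-6-yl]-5-phenyltricyclo[6.2.0.0^{2,7}]deca-2,4,6-trien-1-ol; benzocyclobutenol cis-fused to the cyclobutane, 9-benzyloxy group anti to the arene | O[C@@]12C[C@@H](OCc3ccccc3)[C@@H]1c1c(-c3cc(OCc4ccccc4)cc(=O)o3)c(-c3ccccc3)cc(OCc3ccccc3)c12 | intermediate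
17 | (S)-3,8-bis(benzyloxy)-5-[4-(benzyloxy)-2-oxo-2H-pyran-6-yl]-6-phenyl-3,4-dihydronaphthalen-1(2H)-one | O=C1C[C@@H](OCc2ccccc2)Cc2c1c(OCc1ccccc1)cc(-c1ccccc1)c2-c1cc(OCc2ccccc2)cc(=O)o1 | intermediate
18 | Wailupemycin F, (S)-3,8-dihydroxy-5-(4-hydroxy-2-oxo-2H-pyran-6-yl)-6-phenyl-3,4-dihydronaphthalen-1(2H)-one | O=C1C[C@@H](O)Cc2c1c(O)cc(-c1ccccc1)c2-c1cc(O)cc(=O)o1 | target

**Step count and risks**

Total step count: 10. Longest linear sequence: 9 steps (steps 1–6 and 8–10).

Steps most likely to fail:

1. Step 8. What may go wrong: the aryne is consumed faster by transfer of an allylic hydrogen from 12 (α-arylation instead of ring formation), by addition of the Grignard reagent, or by Diels–Alder capture on the pyranone of a second molecule, so that little cycloadduct forms. The fallback gives up the aryne and takes the stereocentre from the chiral pool; it sets out from 9 and comes back to the route at 17. Commercial ethyl (R)-4-bromo-3-hydroxybutanoate F1 is O-benzylated under acid catalysis (benzyl 2,2,2-trichloroacetimidate, TfOH) to ethyl (R)-3-(benzyloxy)-4-bromobutanoate F2, which AlMe3/EtSH converts into S-ethyl (R)-3-(benzyloxy)-4-bromobutanethioate F3. Zinc insertion into the C–I bond of 9 (Zn, LiCl, THF) should give the arylzinc iodide F4 (not isolated), which does not eliminate the neighbouring triflate, and Fukuyama coupling with F3 (PdCl2(PPh3)2) should give the bromo ketone F5. A nickel-catalysed intramolecular reductive coupling of the aryl triflate with the primary bromide (NiBr2(dme), 4,4'-di-tert-butyl-2,2'-bipyridine, Zn, NaI, DMA) then closes the six-membered ring to 17.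

2. Step 9. What may go wrong: β-scission toward the CH2 carbon instead of the central bond, or oxidation of the benzylic radical followed by loss of benzyl alcohol and aromatisation to a naphthol, or quenching of the photocatalyst by the pyranone. The fallback replaces the radical opening by a two-electron fragmentation after deprotection; it sets out from 16 and comes back at 18. Hydrogenolysis of 16 first (H2, Pd/C, EtOAc) should give the tricyclic triol F6. With K2CO3 in MeOH at 0 °C its cyclobutenoxide should open the central bond in a strain-driven retro-aldol-type fragmentation, and the ortho-acylbenzyl anion is protonated by the solvent to give 18 directly. Elimination is disfavoured there because the C3 oxygen is then a free hydroxyl, a far poorer leaving group than benzyloxide.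

3. Step 7. What may go wrong: incomplete discrimination between the two enantiotopic methylene groups, or loss of benzyloxide from the enolate before silylation, so that the enol ether is not enantiomerically pure. The fallback uses resolution instead of asymmetric deprotonation; it sets out from 10 and comes back at 16. Soft enolisation of 10 (TMSOTf, Et3N, CH2Cl2) gives the racemic enol ether F7. The conditions of step 8 with 9 then give, via the racemic silyl ether F8 (not isolated), the racemic cyclobutenol F9. Preparative HPLC on a chiral stationary phase separates 16 from the (1R,8R,9S) enantiomer F10.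

Further compounds
F1 | step 8 | ethyl (R)-4-bromo-3-hydroxybutanoate | CCOC(=O)C[C@@H](O)CBr
F2 | step 8 | ethyl (R)-3-(benzyloxy)-4-bromobutanoate | CCOC(=O)C[C@@H](OCc1ccccc1)CBr
F3 | step 8 | S-ethyl (R)-3-(benzyloxy)-4-bromobutanethioate | CCSC(=O)C[C@@H](OCc1ccccc1)CBr
F4 | step 8 | {5-(benzyloxy)-2-[4-(benzyloxy)-2-oxo-2H-pyran-6-yl]-3-[(trifluoromethanesulfonyl)oxy]-[1,1'-biphenyl]-4-yl}zinc iodide | O=c1cc(OCc2ccccc2)cc(-c2c(OS(=O)(=O)C(F)(F)F)c([Zn]I)c(OCc3ccccc3)cc2-c2ccccc2)o1
F5 | step 8 | 5-(benzyloxy)-4-[(3R)-3-(benzyloxy)-4-bromobutanoyl]-2-[4-(benzyloxy)-2-oxo-2H-pyran-6-yl]-[1,1'-biphenyl]-3-yl trifluoromethanesulfonate | O=C(C[C@@H](OCc1ccccc1)CBr)c1c(OCc2ccccc2)cc(-c2ccccc2)c(-c2cc(OCc3ccccc3)cc(=O)o2)c1OS(=O)(=O)C(F)(F)F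
F6 | step 9 | (1S,8S,9R)-6-(4-hydroxy-2-oxo-2H-pyran-6-yl)-5-phenyltricyclo[6.2.0.0^{2,7}]deca-2,4,6-triene-1,3,9-triol | O[C@@]12C[C@@H](O)[C@@H]1c1c(-c3cc(O)cc(=O)o3)c(-c3ccccc3)cc(O)c12
F7 | step 7 | racemic {[3-(benzyloxy)cyclobut-1-en-1-yl]oxy}trimethylsilane | C[Si](C)(C)OC1=CC(OCc2ccccc2)C1
F8 | step 7 | racemic silyl ether of F9, relative configuration (1S*,8S*,9R*) as in 15 | C[Si](C)(C)OC12CC(OCc3ccccc3)C1c1c(-c3cc(OCc4ccccc4)cc(=O)o3)c(-c3ccccc3)cc(OCc3ccccc3)c12
F9 | step 7 | racemic 3,9-bis(benzyloxy)-6-[4-(benzyloxy)-2-oxo-2H-pyran-6-yl]-5-phenyltricyclo[6.2.0.0^{2,7}]deca-2,4,6-trien-1-ol, relative configuration (1S*,8S*,9R*) as in 16 | OC12CC(OCc3ccccc3)C1c1c(-c3cc(OCc4ccccc4)cc(=O)o3)c(-c3ccccc3)cc(OCc3ccccc3)c12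
F10 | step 7 | (1R,8R,9S)-3,9-bis(benzyloxy)-6-[4-(benzyloxy)-2-oxo-2H-pyran-6-yl]-5-phenyltricyclo[6.2.0.0^{2,7}]deca-2,4,6-trien-1-ol, the enantiomer of 16 | O[C@]12C[C@H](OCc3ccccc3)[C@H]1c1c(-c3cc(OCc4ccccc4)cc(=O)o3)c(-c3ccccc3)cc(OCc3ccccc3)c12
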